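I began with the easy step, the fork at intermediate A, in a chain where substrate gives intermediate A, intermediate A goes on to side product A or intermediate B, intermediate B passes reversibly to intermediate C, and intermediate C goes on to target or side product B.

- delta: substrate 12 mM; one stirred flow tank at steady state, fed with the mixture as stated, mean residence time 1.5 min
- theta: substrate 12 mM; time 1.5 min; everything together in a closed stirred flask, run for 1.5 min

    substrate → intermediate A (k1 = 0.027 s⁻¹)
    intermediate C → target (k2 = 0.050 s⁻¹)
    intermediate B ⇌ intermediate C (K3 = 6.9, k3 = 0.0037 s⁻¹)
    intermediate C → side product B (k4 = 0.0033 s⁻¹)
    intermediate A → side product A (k5 = 0.025 s⁻¹)
    intermediate A → intermediate B (k6 = 0.047 s⁻¹)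

- the set-up with the highest share of target in all that became target or side product A or side product B, at the outlet or at the end ("none" if the first two lie within 2 percentage points) (delta / theta / none)
- share of target in all that became target or side product A or side product B, at the outlet or at the end, delta
- share of target in all that became target or side product A or side product B, at the outlet or at the end, theta

Intermediate A was used up with a rate constant of 4.32 min⁻¹, larger than substrate's 1.6 min⁻¹, so as a rough estimate I treated its fork as if instantaneous: 34.7% of the charge in the end to side product A and 65.3% to intermediate B. Intermediate C was likewise drained faster than intermediate B fed it, and 93.8% of what reached it became target. That left the forward passage out of intermediate B, the slowest step on the way to target and so the rate-limiting step, and I carried its gate time, the mean wait in intermediate B before that step, 4.50 min, longer than the 1.5 min on offer.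

For the closed flask theta I allowed a lag of 0.849 min for the passage through substrate and intermediate A, so that I reckoned 8.79% of the charge past the gate, and with side product A counted in full my estimate of the share of target came to 18.9%. For the tank delta, the same gate time in the steady balances gave 21.3% of the charge as side product A, 10.0% through the gate and 7.77% as target, a share of 26.3%, so I committed to delta.

The forecast said delta, with 26.1% for delta and 17% for theta, lower for theta than my figure, on the ground that “The stirred tank gives part of the material a much longer stay and keeps intermediate A low”.

The simulation gave delta, with 26.1% for delta and 17.0% for theta, a gap of 9.1 percentage points against the margin of 2 points.

The share of target in theta stood at 17.0% because it was read at 1.5 min, a third of the gate time: intermediate B then held 46.6% of the charge, and the same flask left until 15.0 min gave 60.2%, a rise of 43 points. For the neighbouring reading of theta at 6.0 min, the same gate time and lag put 44.5% of the charge through the gate and the share of target at 52.7%; the run gave 51.6%.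

The numbers of this flask were chosen freely; the result is computed.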